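**Retrosynthetic overview**
1. C5–C6: B-alkyl Suzuki coupling of the 9-BBN adduct of dienol 17 with (Z)-iodoalkene acetate 15.
2. C7–C8 and C6–I: alkoxide-directed anti-carbomagnesiation of propargyl alcohol by the Grignard reagent of chloride 9, then iodinolysis; this fixes the 6,7-olefin geometry.
3. The only ring (the oxolane) is formed once, in step 3: Shi epoxidation of homoallylic alcohol 7 and 5-endo epoxide opening (sets C14).
4. C11–C12 and C13–C14 in one operation: Pd-induced 1,2-shift of the C11 alkyl group from boron to carbon in vinyl borate 5, coupled with 1-bromo-2-methylpropene (sets C12).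
5. C11: Cu-catalysed enantioselective Markovnikov protoboration of 5-chloropent-1-ene.

Assumption: locants follow the geranylgeraniol skeleton (C1 = CH2OH, C7 bears CH2OAc, C11 = CHMe, C12–C15 = oxolane carbons), so the target is 11R,12S,14R with a 2E and a CIP-6Z olefin; the chiral ligands in steps 1 and 2 are specified by the sense of induction they must deliver.

**Step 1**
Reactants: 1 5-chloropent-1-ene
Product: 2 2-[(2R)-5-chloropentan-2-yl]-4,4,5,5-tetramethyl-1,3,2-dioxaborolane
Conditions: CuCl (5 mol%), bulky P-stereogenic QuinoxP*-type bisphosphine (antipode giving R), B2pin2, KOtBu (cat.), MeOH (2 equiv), THF, −40 °C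
Reagents that add atoms: bis(pinacolato)diboron, CC1(C)OB(OC1(C)C)B1OC(C)(C)C(C)(C)O1
Why: Cu-catalysed enantioselective Markovnikov protoboration (borylcupration with boron at the internal carbon, then protonation of C–Cu by MeOH) sets C11 as R by catalyst control; the primary chloride is inert to the boryl-copper at this temperature.

**Step 2**
Reactants: 2 2-[(2R)-5-chloropentan-2-yl]-4,4,5,5-tetramethyl-1,3,2-dioxaborolane; 3 vinylmagnesium chloride; 4 1-bromo-2-methylprop-1-ene
Product: 7 (5S,6R)-9-chloro-2,6-dimethylnon-2-en-5-ol, via vinyl borate complex 5 (not isolated), via homoallylic boronic ester 6 (not isolated)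
Conditions: 3, THF/DMSO, 0 °C → rt; then NaOTf, Pd(OAc)2 (2 mol%), Mandyphos-type ferrocenyl bisphosphine (antipode giving 12S), 4, 60 °C; then NaOH, H2O2, 0 °C → rt
Reagents that add atoms: hydrogen peroxide, OO
Why: Proposed new method: a cationic (bisphosphine)Pd(II)–isobutenyl species (oxidative addition of 4, bromide sequestered by NaOTf) binds the vinyl group of ate complex 5 and triggers a 1,2-shift of the C11 alkyl group from boron to C12 anti to Pd (retention at C11), reductive elimination then joins C13 to C14, and the ligand selects the alkene face and so sets C12 as S by catalyst control before stereoretentive C–B oxidation; the closest known reaction type is the Pd-catalysed enantioselective conjunctive cross-coupling of vinylboron ate complexes, not yet shown for an enantioenriched α-branched secondary alkyl migrating group combined with a β,β-disubstituted alkenyl bromide.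

**Step 3**
Reactants: 7 (5S,6R)-9-chloro-2,6-dimethylnon-2-en-5-ol
Product: 9 (3R,5S)-5-[(2R)-5-chloropentan-2-yl]-2,2-dimethyloxolan-3-ol, via epoxy alcohol 8 (not isolated)
Conditions: D-fructose-derived Shi ketone (30 mol%), Oxone, K2CO3, Bu4NHSO4, MeCN/DMM–borate buffer (pH 10.5), 0 °C; then CSA (10 mol%), CH2Cl2, 0 °C → rt
Reagents that add atoms: potassium peroxymonosulfate (Oxone), [K+].[O-]S(=O)(=O)OO
Why: Shi asymmetric epoxidation of the only alkene gives the (R)-epoxide at C14 by reagent control (spiro transition state), and acid-catalysed 5-endo epoxide opening by the C12 hydroxyl at the tertiary C15 closes the oxolane with C12 and C14 untouched, giving the 3,5-trans ring.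

**Step 4**
Reactants: 9 (3R,5S)-5-[(2R)-5-chloropentan-2-yl]-2,2-dimethyloxolan-3-ol; 10 prop-2-yn-1-ol
Product: 14 (3R,5S)-5-[(2R,6Z)-6-(hydroxymethyl)-7-iodohept-6-en-2-yl]-2,2-dimethyloxolan-3-ol, via Grignard alkoxide 11 (not isolated), via chloromagnesium propargyl alkoxide 12 (not isolated), via alkenylmagnesium chelate 13 (not isolated)
Conditions: 9, i-PrMgCl (1.0 equiv), THF, 0 °C, then Mg (BrCH2CH2Br-activated), 60 °C; 10 (1.5 equiv), i-PrMgCl (1.5 equiv), Et2O/THF, −20 °C; combine, CuI (15 mol%), −10 °C → rt, 16 h; I2, −20 °C; aq. NH4Cl/Na2S2O3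
Reagents that add atoms: iodine, II
Why: Grignard formation on the pre-formed magnesium alkoxide is followed by Cu-catalysed alkoxide-directed anti-carbomagnesiation of the propargyl alkoxide (alkyl to C7, magnesium to C6 held cis to CH2O in a five-membered chelate), and iodinolysis with retention gives the Z-iodide with iodine cis to CH2OH.

**Step 5**
Reactants: 14 (3R,5S)-5-[(2R,6Z)-6-(hydroxymethyl)-7-iodohept-6-en-2-yl]-2,2-dimethyloxolan-3-ol
Product: 15 [(2Z,6R)-6-[(2S,4R)-4-hydroxy-5,5-dimethyloxolan-2-yl]-2-(iodomethylidene)heptyl] acetate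
Conditions: AcCl (1.05 equiv), 2,4,6-collidine, CH2Cl2, −78 °C
Reagents that add atoms: acetyl chloride, CC(Cl)=O
Why: Chemoselective O-acylation of the primary allylic hydroxyl over the hindered secondary hydroxyl next to the quaternary carbon; no stereocentre is touched.

**Step 6**
Reactants: 16 (2E)-3-methylpent-2-en-4-yn-1-ol
Product: 17 (2E)-3-methylpenta-2,4-dien-1-ol
Conditions: H2 (1 atm), Lindlar catalyst, quinoline, EtOAc, rt, stopped at 1 equiv H2
Reagents that add atoms: none
Why: Lindlar semihydrogenation reduces the terminal alkyne to the vinyl group without touching the trisubstituted E-alkene.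

**Step 7**
Reactants: 17 (2E)-3-methylpenta-2,4-dien-1-ol; 15 [(2Z,6R)-6-[(2S,4R)-4-hydroxy-5,5-dimethyloxolan-2-yl]-2-(iodomethylidene)heptyl] acetate
Product: 19 [(2Z,6E)-8-hydroxy-2-[(4R)-4-[(2S,4R)-4-hydroxy-5,5-dimethyloxolan-2-yl]pentyl]-6-methylocta-2,6-dien-1-yl] acetate, via bis-borane adduct 18 (not isolated)
Conditions: 17 (1.5 equiv), 9-BBN (3.3 equiv B–H), THF, 0 °C → rt; then 15, Pd(dppf)Cl2 (5 mol%), AsPh3 (10 mol%), Cs2CO3, DMF/H2O, rt
Reagents that add atoms: none
Why: 9-BBN masks the hydroxyl as a borinate and hydroborates only the monosubstituted vinyl terminus (anti-Markovnikov), and B-alkyl Suzuki–Miyaura coupling with the vinyl iodide proceeds with retention of olefin geometry at room temperature, where the allylic acetate and free hydroxyls survive.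

**Compound list**
1 | 5-chloropent-1-ene | C=CCCCCl | starting material
2 | 2-[(2R)-5-chloropentan-2-yl]-4,4,5,5-tetramethyl-1,3,2-dioxaborolane | ClCCC[C@@H](C)B1OC(C)(C)C(C)(C)O1 | intermediate
3 | vinylmagnesium chloride | C=C[Mg]Cl | starting material
4 | 1-bromo-2-methylprop-1-ene | CC(C)=CBr | starting material
5 | chloromagnesium [(2R)-5-chloropentan-2-yl](ethenyl)(pinacolato)borate | ClCCC[C@@H](C)[B-]1(C=C)OC(C)(C)C(C)(C)O1.[Mg+]Cl | intermediate
6 | 2-[(5S,6R)-9-chloro-2,6-dimethylnon-2-en-5-yl]-4,4,5,5-tetramethyl-1,3,2-dioxaborolane | ClCCC[C@@H](C)[C@@H](B1OC(C)(C)C(C)(C)O1)CC=C(C)C | intermediate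
7 | (5S,6R)-9-chloro-2,6-dimethylnon-2-en-5-ol | ClCCC[C@@H](C)[C@@H](O)CC=C(C)C | intermediate
8 | (2S,3R)-6-chloro-1-[(2R)-3,3-dimethyloxiran-2-yl]-3-methylhexan-2-ol | ClCCC[C@@H](C)[C@@H](O)C[C@H]1OC1(C)C | intermediate
9 | (3R,5S)-5-[(2R)-5-chloropentan-2-yl]-2,2-dimethyloxolan-3-ol | ClCCC[C@@H](C)[C@@H]1C[C@@H](O)C(C)(C)O1 | intermediate
10 | prop-2-yn-1-ol | C#CCO | starting material
11 | [(4R)-4-[(2S,4R)-4-(chloromagnesiooxy)-5,5-dimethyloxolan-2-yl]pentyl]magnesium chloride | Cl[Mg]CCC[C@@H](C)[C@@H]1C[C@@H](O[Mg]Cl)C(C)(C)O1 | intermediate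
12 | chloromagnesium prop-2-yn-1-olate | C#CCO[Mg]Cl | intermediate
13 | (Z)-alkenylmagnesium chloride from 11 and 12, Mg cis to CH2OMgCl | Cl[Mg]OC/C(=C\[Mg]Cl)CCC[C@@H](C)[C@@H]1C[C@@H](O[Mg]Cl)C(C)(C)O1 | intermediate
14 | (3R,5S)-5-[(2R,6Z)-6-(hydroxymethyl)-7-iodohept-6-en-2-yl]-2,2-dimethyloxolan-3-ol | OC/C(=C\I)CCC[C@@H](C)[C@@H]1C[C@@H](O)C(C)(C)O1 | intermediate
15 | [(2Z,6R)-6-[(2S,4R)-4-hydroxy-5,5-dimethyloxolan-2-yl]-2-(iodomethylidene)heptyl] acetate | CC(=O)OC/C(=C\I)CCC[C@@H](C)[C@@H]1C[C@@H](O)C(C)(C)O1 | intermediate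
16 | (2E)-3-methylpent-2-en-4-yn-1-ol | C#C/C(C)=C/CO | starting material
17 | (2E)-3-methylpenta-2,4-dien-1-ol | C=C/C(C)=C/CO | intermediate
18 | 9-[(3E)-3-methyl-5-(9-borabicyclo[3.3.1]nonan-9-yloxy)pent-3-en-1-yl]-9-borabicyclo[3.3.1]nonane | C/C(CCB1C2CCCC1CCC2)=C\COB1C2CCCC1CCC2 | intermediate
19 | [(2Z,6E)-8-hydroxy-2-[(4R)-4-[(2S,4R)-4-hydroxy-5,5-dimethyloxolan-2-yl]pentyl]-6-methylocta-2,6-dien-1-yl] acetate | CC(=O)OC/C(=C\CC/C(C)=C/CO)CCC[C@@H](C)[C@@H]1C[C@@H](O)C(C)(C)O1 | target

**Totals**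
Total steps: 7. Longest linear sequence: 6 (steps 1, 2, 3, 4, 5, 7; step 6 is the side branch).

**Steps most likely to fail**

Step 2 (the proposed new method). The risks are incomplete catalyst control at C12 with the α-branched migrating group, β-hydride elimination, and direct vinyl transfer. The fallback is known chemistry; it sets out from 2 and returns at 7. 4-Methylpent-3-en-1-ol is acylated with 2,4,6-triisopropylbenzoyl chloride to give 4-methylpent-3-en-1-yl 2,4,6-triisopropylbenzoate F1. Deprotonation with s-BuLi/(+)-sparteine (Et2O, −78 °C) gives the configurationally stable (1R)-1-lithio-4-methylpent-3-en-1-yl 2,4,6-triisopropylbenzoate F2. This captures 2 with retention to give the lithium borate complex F3. On warming with MgBr2·OEt2/MeOH the C11 group shifts from boron to C12 with inversion and expels the benzoate, giving 6, which is oxidised (NaOH/H2O2) to 7.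

Step 4. The risks are Grignard formation on an alkoxide-bearing chloride and carbomagnesiation with the Grignard reagent as the limiting partner. The fallback sets out from 9 (through 11) and returns at 14. Grignard reagent 11 is added as the limiting reagent to 2-[tert-butyl(dimethyl)silyl]oxy-N-methoxy-N-methylacetamide to give (6R)-1-[tert-butyl(dimethyl)silyl]oxy-6-[(2S,4R)-4-hydroxy-5,5-dimethyloxolan-2-yl]heptan-2-one F4. Wittig iodomethylenation with the ylide from (iodomethyl)triphenylphosphonium iodide/NaHMDS (THF/HMPA, −78 °C) gives the silyl-protected (Z)-vinyl iodide F5; the α-silyloxy group is expected to direct iodine cis to CH2OSi, as in Z-selective Wittig reactions of α-alkoxy ketones. TBAF then releases 14.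

Step 7. The risks are hydroboration of an unprotected dienol and exposure of the allylic acetate to Pd(0) and aqueous base. The fallback sets out from 14 and 17 and returns at 19. Dienol 17 is silylated (TBSCl, imidazole) to tert-butyl(dimethyl){[(2E)-3-methylpenta-2,4-dien-1-yl]oxy}silane F6 and hydroborated with 9-BBN to the alkylborane F7. F7 is coupled with the unacetylated iodide 14 under the same Pd conditions to give the diol silyl ether F8. Selective acetylation of its only primary hydroxyl (AcCl, collidine, −78 °C) gives the acetate silyl ether F9, and HF·pyridine removes the silyl group to give 19.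

**Further compounds**
F1 | step 2 | 4-methylpent-3-en-1-yl 2,4,6-triisopropylbenzoate | CC(C)=CCCOC(=O)c1c(C(C)C)cc(C(C)C)cc1C(C)C
F2 | step 2 | (1R)-1-lithio-4-methylpent-3-en-1-yl 2,4,6-triisopropylbenzoate | [Li][C@H](CC=C(C)C)OC(=O)c1c(C(C)C)cc(C(C)C)cc1C(C)C
F3 | step 2 | lithium [(2R)-5-chloropentan-2-yl][(1R)-4-methyl-1-(2,4,6-triisopropylbenzoyloxy)pent-3-en-1-yl](pinacolato)borate | ClCCC[C@@H](C)[B-]1(OC(C)(C)C(C)(C)O1)[C@H](CC=C(C)C)OC(=O)c1c(C(C)C)cc(C(C)C)cc1C(C)C.[Li+]
F4 | step 4 | (6R)-1-[tert-butyl(dimethyl)silyl]oxy-6-[(2S,4R)-4-hydroxy-5,5-dimethyloxolan-2-yl]heptan-2-one | CC(C)(C)[Si](C)(C)OCC(=O)CCC[C@@H](C)[C@@H]1C[C@@H](O)C(C)(C)O1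
F5 | step 4 | (3R,5S)-5-[(2R,6Z)-6-{[tert-butyl(dimethyl)silyl]oxymethyl}-7-iodohept-6-en-2-yl]-2,2-dimethyloxolan-3-ol | CC(C)(C)[Si](C)(C)OC/C(=C\I)CCC[C@@H](C)[C@@H]1C[C@@H](O)C(C)(C)O1
F6 | step 7 | tert-butyl(dimethyl){[(2E)-3-methylpenta-2,4-dien-1-yl]oxy}silane | C=C/C(C)=C/CO[Si](C)(C)C(C)(C)C
F7 | step 7 | 9-[(3E)-5-{[tert-butyl(dimethyl)silyl]oxy}-3-methylpent-3-en-1-yl]-9-borabicyclo[3.3.1]nonane | C/C(CCB1C2CCCC1CCC2)=C\CO[Si](C)(C)C(C)(C)C
F8 | step 7 | (3R,5S)-5-[(2R,6Z,10E)-12-{[tert-butyl(dimethyl)silyl]oxy}-6-(hydroxymethyl)-10-methyldodeca-6,10-dien-2-yl]-2,2-dimethyloxolan-3-ol | OC/C(=C\CC/C(C)=C/CO[Si](C)(C)C(C)(C)C)CCC[C@@H](C)[C@@H]1C[C@@H](O)C(C)(C)O1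
F9 | step 7 | [(2Z,6E)-8-{[tert-butyl(dimethyl)silyl]oxy}-2-[(4R)-4-[(2S,4R)-4-hydroxy-5,5-dimethyloxolan-2-yl]pentyl]-6-methylocta-2,6-dien-1-yl] acetate | CC(=O)OC/C(=C\CC/C(C)=C/CO[Si](C)(C)C(C)(C)C)CCC[C@@H](C)[C@@H]1C[C@@H](O)C(C)(C)O1
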